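## Analysis of the target

Compound 13 joins two enolic rings through one methylene group. One half is an acetylated phloroglucinol fused to a 2,3-dihydrofuran (a 5-acetyl-4,6-dihydroxy-2,3-dihydro-1-benzofuran). The other is a 6-ethyl-4-hydroxy-5-methyl-2-pyranone (ring C), and the CH2 runs from benzofuran C7 to pyranone C3. The benzene ring is fully substituted: it carries the ring oxygen, two hydroxyls, the acetyl group, the dihydrofuran CH2 and the bridge. There is one stereocentre, C2 of the dihydrofuran (R), bearing the 6-methylhepta-1,5-dien-2-yl chain; it stands alone, so it must be set by a catalyst and not by relay from another centre. The C2–O1 bond is both allylic and an aryl ether and can be ionised by acid or by zerovalent palladium. The two alkenes are prone to acid-induced cyclisation, the polyphenol is oxidisable, and the aryl–CH2–pyranone bridge can be cleaved by ipso protonation in strong acid. The difficulties are to place three different carbon substituents on a phloroglucinol, to decide which of three phenolic oxygens becomes the ring oxygen, and to bring in the diene and the stereocentre only after all harsh steps. The strategy rests on ring C: pyranone C3 and the bridge CH2 are the α- and β-carbons of a 3-arylpropanoic acid, and C4–C5–C6 with O1 is the enol form of a 2-methyl-3-oxopentanoate. Ring C can therefore be closed at C3–C4 by an ester condensation with the bridge already in place.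

## Retrosynthetic reasoning

**Dihydrofuran ring (O1–C2 and C3–C3a).** Target 13 is cut into aryl iodide 11 and myrcene 12. The ten carbons of 12 map onto C3, C2 and the side chain without any adjustment, and this cut removes the stereocentre, the allylic ether and both alkenes from every earlier step. The forward reaction must add the aryl group to the terminal carbon of the monosubstituted vinyl group of 12. It must close the C–O bond through the hydroxyl para to the acetyl group, not through the one next to it. A chiral phosphine on zerovalent palladium must decide the configuration at C2.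

**Carbon–iodine bond.** Iodide 11 goes back to the acetophloroglucinol 10. The position is the only aromatic C–H left in 10, so an electrophilic iodination has no regiochemical choice.

**Aryl–acetyl bond.** Ketone 10 goes back to triol 9. The two free ring carbons of 9 are equivalent, and the first acyl group deactivates the ring towards a second. The acetyl group also makes the three phenols unequal, which the final ring closure needs.

**Methyl ethers.** Triol 9 goes back to the trimethyl ether 8. The ethers keep the arene inert through the base chemistry and are removed before the acid-sensitive diene is present.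

**Pyranone C3–C4 (key disconnection).** Pyranone 8 is opened to the enol ester 7. The cut lies here because C3 is the natural nucleophile (the α-carbon of an ester) and C4 the natural electrophile (an ester carbonyl). The O1–C2 bond is then only an ester linkage, and the bridge CH2 arrives as an ordinary saturated carbon of an arylpropanoic acid, so no cationic bridge-forming step between two nucleophilic rings is needed. The forward reaction has to deprotonate the acyl α-methylene of 7 without cleaving the enol ester and let that enolate attack the neighbouring ester; the acidity of the product drives it.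

**Enol ester C–O bond.** Enol ester 7 goes back to acid chloride 6 and β-ketoester 5. The acylation must go to oxygen and must place the acyloxy group cis to the ester (Z); otherwise the later ring closure is geometrically impossible. A chelated metal enolate of 5 is the handle for both requirements.

**Propanoic acid chain.** Acid chloride 6 comes from acid 4, which comes by hydrogenation from cinnamic acid 3, the condensation product of aldehyde 1 and malonic acid 2. The two ortho methoxy groups of 1 block cyclisation of the acyl chain onto the ring.

## Alternatives that were turned down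

**Alternative 1:** The dihydrofuran is cut at C2–C3. The ring oxygen is fixed first as an allyl aryl ether and the neighbouring aldehyde carbon is converted into a tosylhydrazone, as in 3-acetyl-2,4-bis(tert-butyldimethylsilyloxy)-6-[(6-methyl-2-methylidenehept-5-en-1-yl)oxy]benzaldehyde N-tosylhydrazone A2. In the forward step the aryl carbene released from A2 on a chiral dirhodium carboxylate inserts into one O–CH2 hydrogen. This gives 1-[(2R)-4,6-bis(tert-butyldimethylsilyloxy)-2-(6-methylhepta-1,5-dien-2-yl)-2,3-dihydrobenzofuran-5-yl]ethanone A1, closing the ring and setting C2 together.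
- For: the ring oxygen is chosen by a plain O-alkylation, so the question of which phenol closes the ring never arises. On this point the alternative is stronger than the chosen route.
- Against: the carbene carries only an aryl group and hydrogen, so dimerisation and azine formation are expected. Cyclopropanation of the 1,1-disubstituted alkene directly beside the C–H bond, through a six-membered arrangement, is a very favourable competitor. The trisubstituted alkene is a further carbene trap, and the aryl ketone competes when the hydrazone is made.
- A1 also still lacks ring C. After desilylation, 6-ethyl-4-hydroxy-5-methyl-2H-pyran-2-one A3 would have to be joined to C7 through a one-carbon electrophile. That is bridge chemistry between two nucleophiles, with symmetric dimers as by-products, on a compound that already holds the acid-sensitive allylic ether and diene.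
- Comparison: the chosen route carries the bridge carbon from the first step and closes its rings by reactions with close precedent. What it gives up is the unambiguous placement of the ring oxygen.

**Alternative 2:** The same two bonds are cut as in the last step of the chosen route, but on a small aryl iodide. 1-[4-Hydroxy-3-iodo-2,6-bis(methoxymethoxy)phenyl]ethanone A5 and myrcene 12 combine under chiral zerovalent palladium to give 1-[(2R)-4,6-bis(methoxymethoxy)-2-(6-methylhepta-1,5-dien-2-yl)-2,3-dihydrobenzofuran-5-yl]ethanone A4.
- For: A5 has a single free hydroxyl, so the regiochemistry of ring closure is not in doubt. It is a neutral substrate close to those on which this reaction type is established, so the enantioselectivity is easier to predict. On both points this alternative is stronger, and it is convergent.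
- Against: A5 needs the two chelated hydroxyls protected while the para hydroxyl stays free, the reverse of their natural order of reactivity, which costs several protecting-group steps. The acetals must be removed with acid after the diene and the allylic ether are in place. Ring C (A3) must again be attached at the very end through a one-carbon electrophile, with the homodimer problem described above.
- Comparison: the chosen route uses the same annulation on a more demanding substrate. In exchange it has no protecting-group steps beyond three methyl ethers, no late bridge formation, and all strongly acidic steps come before the diene is introduced.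

**Alternative 3:** Ring C is cut at C4–C5 and O1–C2. Trimethyl(pent-2-en-3-yloxy)silane A8 is acylated at carbon by one acid chloride group of 2-[(3-acetyl-2,4,6-trimethoxyphenyl)methyl]propanedioyl dichloride A7 and at the enol oxygen by the other. This gives 3-[(3-acetyl-2,4,6-trimethoxyphenyl)methyl]-6-ethyl-4-hydroxy-5-methyl-2H-pyran-2-one A6.
- For: two bonds and the ring form in one convergent step from a symmetric ketone equivalent, and the bridge is in place as in the chosen route. The acetyl group is already present, which saves the late acetylation. On step count this alternative is equal or slightly better.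
- Against: A7 is a monosubstituted malonyl dichloride, which loses hydrogen chloride easily to a chlorocarbonyl ketene and oligomerises. It carries an aryl methyl ketone, and aryl methyl ketones are themselves converted into 6-aryl-4-hydroxy-2-pyranones by malonyl dichlorides, so A7 can react with itself. Acid is set free beside an electron-rich ring, and the order of C- and O-acylation of A8 is not under control.
- Comparison: the chosen route makes O1–C2 as a simple ester and then closes C3–C4 intramolecularly under aprotic basic conditions with no free bis-electrophile. It is one step longer, but each bond is formed in a separate event.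

Key step: step 4

Assumption: ethyl 2-methyl-3-oxopentanoate is used as the commercial racemate; its stereocentre becomes the sp2 carbon C5 of the pyranone and has no influence on the route.

## Route

Step 1
Reactants: 1 2,4,6-trimethoxybenzaldehyde; 2 malonic acid
Product: 3 (2E)-3-(2,4,6-trimethoxyphenyl)prop-2-enoic acid
Conditions: 2 (2 equiv), pyridine, piperidine (cat.), 100 °C; then aq. HCl
Reagents that add atoms: none
Why: Knoevenagel–Doebner condensation; the arylidene malonic acid loses CO2 in hot pyridine to give the E acid, and the two ortho methoxy groups slow the addition but do not block it.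

Step 2
Reactants: 3 (2E)-3-(2,4,6-trimethoxyphenyl)prop-2-enoic acid
Product: 4 3-(2,4,6-trimethoxyphenyl)propanoic acid
Conditions: H2 (1 atm), 10% Pd/C, EtOAc–MeOH, rt
Reagents that add atoms: none
Why: Heterogeneous catalytic hydrogenation of the conjugated C=C bond; the aryl ethers and the carboxylic acid are inert under these conditions.

Step 3
Reactants: 4 3-(2,4,6-trimethoxyphenyl)propanoic acid; 5 ethyl 2-methyl-3-oxopentanoate
Product: 7 ethyl (2Z)-2-methyl-3-{[3-(2,4,6-trimethoxyphenyl)propanoyl]oxy}pent-2-enoate, via 3-(2,4,6-trimethoxyphenyl)propanoyl chloride 6 (not isolated)
Conditions: 4, 1-chloro-N,N,2-trimethylprop-1-en-1-amine (1.1 equiv), CH2Cl2, 0 °C → rt; separately 5 (1.1 equiv), NaH (1.05 equiv), Et2O, 0 °C; solution of 6 added, 0 °C → rt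
Reagents that add atoms: none
Why: O-Acylation of a β-ketoester enolate by an acid chloride; the sodium enolate of 5 in ether is a U-shaped chelate, so acylation at the ketone-derived oxygen should place the acyloxy group cis to the ester (Z), as in the Z-selective enol phosphorylation, sulfonylation and triflation of chelated β-ketoester enolates. The α-methyl group disfavours C-acylation, which would create a quaternary carbon. The neutral α-chloroenamine makes 6 without HCl or chloroiminium electrophiles that could attack the trimethoxyphenyl ring.

Step 4
Reactants: 7 ethyl (2Z)-2-methyl-3-{[3-(2,4,6-trimethoxyphenyl)propanoyl]oxy}pent-2-enoate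
Product: 8 6-ethyl-4-hydroxy-5-methyl-3-[(2,4,6-trimethoxyphenyl)methyl]-2H-pyran-2-one
Conditions: 7 added slowly to LiN(SiMe3)2 (2.5 equiv), THF, −78 °C; then → −20 °C; 1 M HCl
Reagents that add atoms: none
Why: Intramolecular Claisen (Dieckmann-type) condensation, the reaction type by which O-acyl salicylates give 4-hydroxycoumarins and O-acyl β-hydroxyacrylates give 4-hydroxy-2-pyranones. LiN(SiMe3)2 removes a proton from the CH2 next to the enol-ester carbonyl (the future C3), and the lithium ester enolate adds to the carbonyl of the conjugated ethyl ester (the future C4). The ring closes in a 6-(enolendo)-exo-trig mode: the enolate C=C lies inside the forming ring, the attacked C=O outside it, and the O1–C2 ester bond is already present. Collapse of the tetrahedral intermediate expels the ester alkoxide, and the pyran-2,4-dione formed is deprotonated at once at C3 to the 4-oxido-2-pyranone, which takes the product out of all equilibria and drives the closure. No stereocentre is created. The selectivity needed is deprotonation at the acyl α-methylene and C-attack on the ethyl ester in preference to loss of the acyl group by ketene elimination or by attack of base at the enol-ester carbonyl; the Z geometry of 7 holds the ethyl ester within bonding distance of the enolate carbon, the hindered amide at low temperature does not add to the enol ester, and inverse addition into excess base ensures every molecule is enolised before any alkoxide is released. Deprotonation at the γ-CH2 of the enoate is a harmless side equilibrium, because that dienolate has no low-energy path for acyl transfer and is covered by the excess of base.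

Step 5
Reactants: 8 6-ethyl-4-hydroxy-5-methyl-3-[(2,4,6-trimethoxyphenyl)methyl]-2H-pyran-2-one
Product: 9 6-ethyl-4-hydroxy-5-methyl-3-[(2,4,6-trihydroxyphenyl)methyl]-2H-pyran-2-one
Conditions: BBr3 (6 equiv), CH2Cl2, −78 °C → 0 °C; then H2O
Reagents that add atoms: none
Why: Lewis-acid cleavage of aryl methyl ethers by BBr3 (coordination at oxygen, then bromide attack at methyl); the pyranone is only O-borylated and is released on hydrolysis. Low temperature limits ipso protonation of the electron-rich ring at the bridge carbon.

Step 6
Reactants: 9 6-ethyl-4-hydroxy-5-methyl-3-[(2,4,6-trihydroxyphenyl)methyl]-2H-pyran-2-one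
Product: 10 3-[(3-acetyl-2,4,6-trihydroxyphenyl)methyl]-6-ethyl-4-hydroxy-5-methyl-2H-pyran-2-one
Conditions: Ac2O (1.3 equiv), BF3·OEt2, 1,4-dioxane, 0 °C → rt; then MeOH–H2O, 50 °C
Reagents that add atoms: acetic anhydride, CC(=O)OC(C)=O
Why: Friedel–Crafts C-acylation of a phloroglucinol promoted by BF3; the two free ring carbons are equivalent, and the product is held as a boron chelate with a deactivated ring, so a second acylation should not follow. Pyranone C3 and C5 are both substituted, and any O-acetate is solvolysed in the warm aqueous methanol.

Step 7
Reactants: 10 3-[(3-acetyl-2,4,6-trihydroxyphenyl)methyl]-6-ethyl-4-hydroxy-5-methyl-2H-pyran-2-one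
Product: 11 3-[(3-acetyl-2,4,6-trihydroxy-5-iodophenyl)methyl]-6-ethyl-4-hydroxy-5-methyl-2H-pyran-2-one
Conditions: NIS (1.05 equiv), DMF, 0 °C, dark
Reagents that add atoms: N-iodosuccinimide, O=C1CCC(=O)N1I
Why: Electrophilic aromatic iodination at the only aromatic C–H, which lies between two hydroxyls and is strongly activated; one equivalent at 0 °C limits ipso attack at the bridge carbon.

Step 8
Reactants: 11 3-[(3-acetyl-2,4,6-trihydroxy-5-iodophenyl)methyl]-6-ethyl-4-hydroxy-5-methyl-2H-pyran-2-one; 12 myrcene (7-methyl-3-methylideneocta-1,6-diene)
Product: 13 3-{[(2R)-5-acetyl-4,6-dihydroxy-2-(6-methylhepta-1,5-dien-2-yl)-2,3-dihydro-1-benzofuran-7-yl]methyl}-6-ethyl-4-hydroxy-5-methyl-2H-pyran-2-one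
Conditions: 12 (3 equiv), Pd2(dba)3·CHCl3 (5 mol %), chiral sulfinamide monophosphine ligand of the TY-Phos type (20 mol %, antipode giving 2R, assigned in a preliminary model experiment), PhONa (3 equiv), THF–CH2Cl2, 40 °C, argon; then aq. NH4Cl
Reagents that add atoms: none
Why: Enantioselective palladium-catalysed heteroannulation of an ortho-halophenol with a 1,3-diene (Heck insertion, then Tsuji–Trost-type C–O closure): the arylpalladium from 11 adds to the terminal CH2 of the monosubstituted vinyl group of 12, and the π-allyl complex is closed to the five-membered ring by the phenoxide at the internal allyl carbon. The two allyl faces interconvert by η3–η1–η3 slippage at the unsubstituted CH2 terminus, so the chiral phosphine decides the configuration in the C–O bond-forming step. Of the two hydroxyls beside the iodide, the one para to the acetyl group is the more acidic and is not held in the hydrogen bond to the ketone, so it should be the phenoxide that closes the ring.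

## Compound list

1 | 2,4,6-trimethoxybenzaldehyde | COc1cc(OC)c(C=O)c(OC)c1 | starting material
2 | malonic acid | OC(=O)CC(=O)O | starting material
3 | (2E)-3-(2,4,6-trimethoxyphenyl)prop-2-enoic acid | COc1cc(OC)c(/C=C/C(=O)O)c(OC)c1 | intermediate
4 | 3-(2,4,6-trimethoxyphenyl)propanoic acid | COc1cc(OC)c(CCC(=O)O)c(OC)c1 | intermediate
5 | ethyl 2-methyl-3-oxopentanoate (racemic) | CCC(=O)C(C)C(=O)OCC | starting material
6 | 3-(2,4,6-trimethoxyphenyl)propanoyl chloride | COc1cc(OC)c(CCC(=O)Cl)c(OC)c1 | intermediate
7 | ethyl (2Z)-2-methyl-3-{[3-(2,4,6-trimethoxyphenyl)propanoyl]oxy}pent-2-enoate | CCOC(=O)/C(C)=C(/CC)OC(=O)CCc1c(OC)cc(OC)cc1OC | intermediate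
8 | 6-ethyl-4-hydroxy-5-methyl-3-[(2,4,6-trimethoxyphenyl)methyl]-2H-pyran-2-one | CCc1oc(=O)c(Cc2c(OC)cc(OC)cc2OC)c(O)c1C | intermediate
9 | 6-ethyl-4-hydroxy-5-methyl-3-[(2,4,6-trihydroxyphenyl)methyl]-2H-pyran-2-one | CCc1oc(=O)c(Cc2c(O)cc(O)cc2O)c(O)c1C | intermediate
10 | 3-[(3-acetyl-2,4,6-trihydroxyphenyl)methyl]-6-ethyl-4-hydroxy-5-methyl-2H-pyran-2-one | CCc1oc(=O)c(Cc2c(O)cc(O)c(C(C)=O)c2O)c(O)c1C | intermediate
11 | 3-[(3-acetyl-2,4,6-trihydroxy-5-iodophenyl)methyl]-6-ethyl-4-hydroxy-5-methyl-2H-pyran-2-one | CCc1oc(=O)c(Cc2c(O)c(I)c(O)c(C(C)=O)c2O)c(O)c1C | intermediate
12 | myrcene (7-methyl-3-methylideneocta-1,6-diene) | C=CC(=C)CCC=C(C)C | starting material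
13 | 3-{[(2R)-5-acetyl-4,6-dihydroxy-2-(6-methylhepta-1,5-dien-2-yl)-2,3-dihydro-1-benzofuran-7-yl]methyl}-6-ethyl-4-hydroxy-5-methyl-2H-pyran-2-one | C=C(CCC=C(C)C)[C@H]1Cc2c(O)c(C(C)=O)c(O)c(Cc3c(O)c(C)c(CC)oc3=O)c2O1 | target

## Step count and risk

Total step count: 8. Longest linear sequence: 8 steps (1 → 13).

**Step 4 (key step).** The most likely failure is loss of the acyl group instead of ring closure. It could occur by ketene elimination from the ester enolate, with the β-ketoester enolate as leaving group, or by attack of liberated alkoxide at the enol-ester carbonyl before all substrate is enolised. The fallback builds ring C first and makes the C3–CH2 bond afterwards. It sets out from aldehyde 1. Purchased trimethyl(pent-2-en-3-yloxy)silane and malonyl dichloride are combined in CH2Cl2 at −78 °C → rt, a known pyranone synthesis by C- then O-acylation, to give 6-ethyl-4-hydroxy-5-methyl-2H-pyran-2-one F1. F1 and 1 are then condensed with L-proline (cat.) and diethyl 2,6-dimethyl-1,4-dihydropyridine-3,5-dicarboxylate in CH2Cl2 at rt. The Knoevenagel product 6-ethyl-5-methyl-3-[(2,4,6-trimethoxyphenyl)methylidene]-2H-pyran-2,4(3H)-dione F2 is reduced in the flask by hydride transfer to its C=C bond. This known three-component reductive alkylation comes back to the route at 8.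

**Step 8.** The most likely failure is insufficient enantiocontrol, because the multiply deprotonated substrate can bind the chiral palladium complex. Ring closure through the hydroxyl next to the acetyl group, re-ionisation of the allylic aryl ether product by zerovalent palladium, and reductive loss of iodine are further possible losses. The fallback gives up catalyst control and sets out from 11. Ligand-free heteroannulation with 12 (Pd(OAc)2, NaHCO3, n-Bu4NCl, DMF, 80 °C) should give racemic 3-{[5-acetyl-4,6-dihydroxy-2-(6-methylhepta-1,5-dien-2-yl)-2,3-dihydro-1-benzofuran-7-yl]methyl}-6-ethyl-4-hydroxy-5-methyl-2H-pyran-2-one F3. Resolution of F3 by preparative HPLC on a chiral stationary phase then gives 13.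

**Step 3.** The most likely failure is acylation through a non-chelated enolate, giving the E enol ester, which cannot cyclise; C-acylation at the methyl-bearing carbon is the second risk. The fallback avoids metal enolates and sets out from 4. Dehydration with N,N'-dicyclohexylcarbodiimide (0.5 equiv, CH2Cl2, 0 °C) gives 3-(2,4,6-trimethoxyphenyl)propanoic anhydride F4. F4 acylates the hydrogen-bonded cis-enol of 5 under acid catalysis (TsOH cat., toluene, 50 °C), where the intramolecular hydrogen bond of the enol fixes the Z geometry. The sequence comes back to the route at 7.

**Step 5.** The most likely failure is acid-induced cleavage or scrambling of the aryl–CH2–pyranone bridge by ipso protonation of the very electron-rich ring during ether cleavage. The fallback changes the order of events and sets out from 8. Friedel–Crafts acetylation first (AcCl, SnCl4, CH2Cl2, −20 °C) gives 3-[(3-acetyl-2,4,6-trimethoxyphenyl)methyl]-6-ethyl-4-hydroxy-5-methyl-2H-pyran-2-one F5. Its acetyl group lowers the basicity of the ring, so the following BBr3 demethylation (CH2Cl2, −78 °C → 0 °C) meets an arene that is much harder to protonate at the bridge carbon. This reaches 10 directly, bypassing 9 and step 6.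

## Further compounds

F1 | step 4 | 6-ethyl-4-hydroxy-5-methyl-2H-pyran-2-one | CCc1oc(=O)cc(O)c1C
F2 | step 4 | 6-ethyl-5-methyl-3-[(2,4,6-trimethoxyphenyl)methylidene]-2H-pyran-2,4(3H)-dione | CCC1=C(C)C(=O)C(=Cc2c(OC)cc(OC)cc2OC)C(=O)O1
F3 | step 8 | racemic 3-{[5-acetyl-4,6-dihydroxy-2-(6-methylhepta-1,5-dien-2-yl)-2,3-dihydro-1-benzofuran-7-yl]methyl}-6-ethyl-4-hydroxy-5-methyl-2H-pyran-2-one | C=C(CCC=C(C)C)C1Cc2c(O)c(C(C)=O)c(O)c(Cc3c(O)c(C)c(CC)oc3=O)c2O1
F4 | step 3 | 3-(2,4,6-trimethoxyphenyl)propanoic anhydride | COc1cc(OC)c(CCC(=O)OC(=O)CCc2c(OC)cc(OC)cc2OC)c(OC)c1
F5 | step 5 | 3-[(3-acetyl-2,4,6-trimethoxyphenyl)methyl]-6-ethyl-4-hydroxy-5-methyl-2H-pyran-2-one | CCc1oc(=O)c(Cc2c(OC)cc(OC)c(C(C)=O)c2OC)c(O)c1C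
A1 | alternative 1 | 1-[(2R)-4,6-bis(tert-butyldimethylsilyloxy)-2-(6-methylhepta-1,5-dien-2-yl)-2,3-dihydrobenzofuran-5-yl]ethanone | C=C(CCC=C(C)C)[C@H]1Cc2c(O[Si](C)(C)C(C)(C)C)c(C(C)=O)c(O[Si](C)(C)C(C)(C)C)cc2O1
A2 | alternative 1 | 3-acetyl-2,4-bis(tert-butyldimethylsilyloxy)-6-[(6-methyl-2-methylidenehept-5-en-1-yl)oxy]benzaldehyde N-tosylhydrazone | C=C(CCC=C(C)C)COc1cc(O[Si](C)(C)C(C)(C)C)c(C(C)=O)c(O[Si](C)(C)C(C)(C)C)c1C=NNS(=O)(=O)c1ccc(C)cc1
A3 | alternative 1 | 6-ethyl-4-hydroxy-5-methyl-2H-pyran-2-one | CCc1oc(=O)cc(O)c1C
A4 | alternative 2 | 1-[(2R)-4,6-bis(methoxymethoxy)-2-(6-methylhepta-1,5-dien-2-yl)-2,3-dihydrobenzofuran-5-yl]ethanone | C=C(CCC=C(C)C)[C@H]1Cc2c(OCOC)c(C(C)=O)c(OCOC)cc2O1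
A5 | alternative 2 | 1-[4-hydroxy-3-iodo-2,6-bis(methoxymethoxy)phenyl]ethanone | CC(=O)c1c(OCOC)cc(O)c(I)c1OCOC
A6 | alternative 3 | 3-[(3-acetyl-2,4,6-trimethoxyphenyl)methyl]-6-ethyl-4-hydroxy-5-methyl-2H-pyran-2-one | CCc1oc(=O)c(Cc2c(OC)cc(OC)c(C(C)=O)c2OC)c(O)c1C
A7 | alternative 3 | 2-[(3-acetyl-2,4,6-trimethoxyphenyl)methyl]propanedioyl dichloride | CC(=O)c1c(OC)cc(OC)c(CC(C(=O)Cl)C(=O)Cl)c1OC
A8 | alternative 3 | trimethyl(pent-2-en-3-yloxy)silane | CC=C(CC)O[Si](C)(C)C
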